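Time brings the west run no change that its late readings can show: target reads 71.1% at 12.0 min and 70.8% at 15.0 min, a difference inside a scatter of 1 percentage point.

| flask | solid electrophile | nucleophile | protic impurity | remark | time |
|---|---|---|---|---|---|
| north-east | 1 M | 0.90 equiv | 0.30 M | the very flask that is asked about, followed so far |  |
| west | 1 M | 1.4 equiv | 0.30 M | run made earlier |  |
| flask | 1.0 M | 0.900 equiv | 0.300 M |  | 15 min |

| run | time / min | solid electrophile / % | target / % |
|---|---|---|---|
| north-east | 0.833 | 83.8 | 6.0 |
| north-east | 1.50 | 75.6 | 11.4 |
| north-east | 2.50 | 61.8 | 20.1 |
| north-east | 3.00 | 54.9 | 23.8 |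
| north-east | 4.00 | 39.3 | 30.4 |
| north-east | 5.00 | 27.2 | 37.9 |
| north-east | 6.00 | 14.6 | 41.9 |
| west | 2.00 | 68.4 | 19.5 |
| west | 4.00 | 38.6 | 41.5 |
| west | 6.00 | 10.0 | 56.3 |
| west | 8.00 | 0 | 67.2 |
| west | 10.0 | 0 | 70.4 |
| west | 12.0 | 0.2 | 71.1 |
| west | 15.0 | 0.3 | 70.8 |

(standard deviation of a reading: 1 percentage point)

- part of the solid electrophile that has reacted (what has only dissolved counts as not reacted) at 15 min
- share of the unused nucleophile that is free and not bound as protonated nucleophile, at 15 min

- at the start none of the solid electrophile is in solution
- what has only dissolved of solid electrophile counts as not reacted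
- the earlier runs do not show how much of nucleophile is bound; that part of a forecast is a guess

The bench rule allows one nucleophile per target, which makes nucleophile the limiting reagent of the north-east flask and promises target up to its 0.900 equiv. The rule meets its border in the west run, where 1.4 equiv of nucleophile gave that target reading at 12.0 min. Their ratio is the nucleophile cost, equivalents charged per target formed, 1.97, and not one. The protonated nucleophile would account for this if each target made took a second nucleophile into the bound form. A molecule of electrophile also has another exit: the 28.9% of the west charge not read as target at 12.0 min stands close to the 0.30 M of protic impurity. The west run cannot separate these two readings, so the reckoning made here assumes both. The north-east flask then reacts that 28.9% plus 0.900 equiv divided by the cost, giving c near 74.6%, with the unused nucleophile in the bound form and fr low.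

The forecast stands higher, at 94% and 80%, on the ground that “If the impurity is mostly consumed, most leftover nucleophile is free.”

The flask gives c = 83.2% and fr = 5.17%, and at 15.0 min it holds 0.346 M protonated nucleophile beside 0.189 M acid set free.

    electrophile + nucleophile → acid set free + target (k = 1.60 L mol⁻¹ min⁻¹)
    nucleophile + acid set free ⇌ protonated nucleophile, settled at all times (K = 97.0 L mol⁻¹)
    electrophile + protic impurity → quenched substrate (k = 1.70 L mol⁻¹ min⁻¹)
    solid electrophile ⇌ electrophile, rate k4*(cs4 - [electrophile]) while solid is left; crystals form when [electrophile] > cs4 (solubility = 0.750 M, k = 0.230 min⁻¹)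

The reckoning falls short by 8.6 points, which at the cost of 1.97 stands for 0.169 equivalents of nucleophile, a figure to set beside that unbound acid. The neighbour with 0.540 equiv reckons as 56.3%. Computed, that neighbour gives 66.2%, a shortfall worth 0.195 equivalents beside 0.194 M acid set free.

Readings and results are calculated with constants of no real substance, and the scatter is random.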